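Work back from late times. If each product takes one reagent, the 1.58 M of substrates in alder meet 2.37 M of reagent, a ratio of 1.50. Substrate is then the limiting reagent, and complete conversion leaves 33.3% of the reagent's charge. What remains is how fast alder, followed on to 2.5 h, approaches that end; oak differs from it in precatalyst.

all flasks: left-handed substrate 0.79 M; right-handed substrate 0.79 M; reagent 2.37 M; racemization catalyst 26 mM
- alder: precatalyst 7.9 mM; the very flask that is asked about, followed so far
- oak: precatalyst 4 mM; run made earlier
- flask: precatalyst 7.9 mM; time 2.5 h

| run | time / min | left-handed substrate / % | right-handed substrate / % | left-handed product / % |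
|---|---|---|---|---|
| alder | 5.00 | 48 | 53 | 0 |
| alder | 15.0 | 45 | 48 | 3 |
| alder | 30.0 | 45 | 51 | 6 |
| alder | 40.0 | 42 | 45 | 8 |
| alder | 60.0 | 39 | 41 | 16 |
| oak | 10.0 | 50 | 47 | 0 |
| oak | 25.0 | 51 | 47 | 1 |
| oak | 50.0 | 45 | 46 | 7 |
| oak | 80.0 | 41 | 46 | 11 |
| oak | 120 | 34 | 39 | 19 |

(standard deviation of a reading: 2 percentage points)

- free catalyst is single-handed; left-handed substrate and right-handed substrate are mirror images of each other, charged as a racemate, each of them at the stated concentration
- an excess is the difference of the two amounts in percent of their sum
- an excess is below zero if the other one leads

- part of the left-handed substrate and right-handed substrate charged together that has reacted at 2.5 h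
- excess of left-handed product over right-handed product in the product at 2.5 h
- excess of right-handed substrate over left-handed substrate among what is left of the two at 2.5 h

The first rung is racemization. At 60.0 min, the alder readings give 20.0% reacted, so by balance left-handed product leads right-handed by 12 percentage points. Without interconversion the substrate gap would equal that lead, but it reads 2 points, smaller. In oak at 120 min, the readings give 27.0% reacted and a product excess of 40.7%, against 60.0% in alder at 60.0 min, so they hold that excess only loosely.

The next rung is the release of catalyst. For a reacted part c, take the second-order integral with unequal charges, G = q/(q − 1) · ln[(1 − c/q)/(1 − c)], with q the ratio above, and set G equal to k times precatalyst charged times time past a lag. The readings give G = 0.240 for alder and 0.349 for oak. Together they yield a lag of 27.9 min and k = 0.947 /M/min, the loading rate constant, both readings with their scatter.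

The last rung is conversion itself, with a time in alder of 134 min per unit of G, longer than the lag. At 2.5 h, G = 0.913, so I expect 51.6% reacted.

The forecast gives 52% reacted, product excess 52% and substrate excess 5%, saying “The substrates stay nearly racemic, so racemization keeps up”.

The flask gives 52.5% reacted, product excess 36.7% and substrate excess 5.74%.

    reagent → decomposition product (k = 3.50 × 10⁻⁵ /min)
    reagent + free catalyst + left-handed substrate → free catalyst + left-handed product (k = 0.660 /M²/min)
    precatalyst → free catalyst (k = 0.0240 /min)
    left-handed substrate + racemization catalyst ⇌ right-handed substrate + racemization catalyst, rate k4*[racemization catalyst]*[left-handed substrate] forward; the back reaction follows from the equilibrium constant (k = 0.770 /M/min)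
    reagent + free catalyst + right-handed substrate → free catalyst + right-handed product (k = 0.280 /M²/min)

The selectivity factor is 2.36. At 1.25 h, the loading rate constant gives 27.2%, and the flask held 27.0%. For the neighbour charged with 0.0047 M of precatalyst, the same constant and lag give 37.3% reacted at 2.5 h. That flask gives 38.3%.

The numbers in the tables are calculated with constants of no real substance; the scatter is artificial.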